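**Plan**

- Retrosynthesis: the acetate ester and the ketal on the glycol are removed first; the methine C1' is then cut from C3 of ring B and, after that, from C2 of ring A, leaving indole, tryptophol and a three-carbon α,β-dioxygenated aldehyde.
- Enabling feature: C1' is bonded to C2 of ring A and to C3 of ring B, and the oxygen of the two-carbon chain on C3 of ring A can reach C1'. That oxygen can bind the aldehyde carbon as an oxocarbenium ion, deliver it to C2 of ring A, and later leave C1' again.
- Forward: diacetone-D-mannitol 1 is cleaved to (R)-glyceraldehyde acetonide 2; tryptophol 3 and 2 close a pyran ring; indole 4 then opens this transient pyranoindole 5 to the bis(indolyl)methine alcohol 6; acetylation gives 7 and ketal hydrolysis the target 8.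
- Stereochemistry: C2' is carried unchanged from D-mannitol through 2; C1' is set in the key step by 1,2-induction from the dioxolane (allylic strain plus Felkin–Anh polar control).

Key step: step 2

Remark: ring A is the 2,3-disubstituted indole, ring B the 3-substituted indole, C1' the methine between them, C2'/C3' the glycol carbons. The target is read as (1'S,2'S); its C2' corresponds spatially to C2 of (R)-glyceraldehyde acetonide, and the descriptor changes from R to S only because the CIP ranking of the neighbours changes.

**Step 1**
Reactants: 1 1,2:5,6-di-O-isopropylidene-D-mannitol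
Product: 2 (R)-2,2-dimethyl-1,3-dioxolane-4-carbaldehyde
Conditions: NaIO4, sat. aq NaHCO3, CH2Cl2, 0 °C to rt; organic layer dried (MgSO4), concentrated cold and used at once
Reagents that add atoms: none
Why: Malaprade glycol cleavage of the only free 1,2-diol of the C2-symmetric substrate should give two equivalents of the aldehyde, whose stereocenter is the C2/C5 centre of D-mannitol and is not touched in the buffered two-phase medium.

**Step 2**
Reactants: 3 tryptophol; 2 (R)-2,2-dimethyl-1,3-dioxolane-4-carbaldehyde; 4 indole
Product: 6 2-{2-[(S)-[(4S)-2,2-dimethyl-1,3-dioxolan-4-yl](1H-indol-3-yl)methyl]-1H-indol-3-yl}ethan-1-ol, via 1-(dioxolan-4-yl)tetrahydropyrano[3,4-b]indole 5 (not isolated)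
Conditions: 3 (1.1 equiv), 2 (1.0 equiv), Sc(OTf)3 (10 mol%), 4 Å MS, MeCN, 0 °C to rt; then 4 (3 equiv), rt to 50 °C
Reagents that add atoms: none
Why: Proposed new method: the hemiacetal of 3 and 2 should lose water under Sc(OTf)3 to an oxocarbenium ion that ring A captures at C2 (directly, or at C3 followed by 1,2-shift), closing the pyran ring of 5 in the 6-endo-trig mode; on warming, the Lewis acid should ionise the C1'–O bond of 5 to an indol-2-ylmethyl cation delocalised over C3 and N1 of ring A, and indole 4 adds through its C3, which frees the chain hydroxyl and leaves no ring closed. The closest known reaction types are the oxa-Pictet–Spengler cyclisation of tryptophols with aldehydes and the acid-catalysed Friedel–Crafts alkylation of indoles by 2-indolylmethanols; the new element is their coupling in one flask with a cyclic ether as the leaving group. The pyran C1 centre of 5 is erased on ionisation, so both of its epimers converge on the same cation. The one new stereocenter, C1', is set in the trapping: allylic strain against the flank of ring A should hold the C2'–H bond in the plane of the cation, the C2'–O bond then stands perpendicular, and indole enters anti to it (Felkin–Anh polar sense), which is predicted to give (1'S) beside the (2'S) centre carried over from 2. The step needs cross- over homo-coupling and attack at C2 of ring A: the chain oxygen delivers the aldehyde to C2, and 2 is the limiting component and is consumed before 4 is added, so the symmetrical bis(indol-3-yl)methane cannot form. The ring A nitrogen is left unprotected because its lone pair is the donor that makes ionisation feasible next to the electron-poor dioxolane carbon, and the sieves take up the water of condensation so that the ketal is not hydrolysed.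

**Step 3**
Reactants: 6 2-{2-[(S)-[(4S)-2,2-dimethyl-1,3-dioxolan-4-yl](1H-indol-3-yl)methyl]-1H-indol-3-yl}ethan-1-ol
Product: 7 2-{2-[(S)-[(4S)-2,2-dimethyl-1,3-dioxolan-4-yl](1H-indol-3-yl)methyl]-1H-indol-3-yl}ethyl acetate
Conditions: Ac2O (1.5 equiv), pyridine, CH2Cl2, 0 °C to rt
Reagents that add atoms: acetic anhydride, CC(=O)OC(C)=O
Why: Acyl transfer (esterification) to the single hydroxyl group should be clean, since the indole N–H groups are not acylated by Ac2O in pyridine without a stronger base and the ketal and both stereocenters are inert to these conditions.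

**Step 4**
Reactants: 7 2-{2-[(S)-[(4S)-2,2-dimethyl-1,3-dioxolan-4-yl](1H-indol-3-yl)methyl]-1H-indol-3-yl}ethyl acetate
Product: 8 Colletotryptin C, 2-{2-[(1S,2S)-2,3-dihydroxy-1-(1H-indol-3-yl)propyl]-1H-indol-3-yl}ethyl acetate
Conditions: AcOH/H2O (4:1), 40 °C
Reagents that add atoms: none
Why: Acid-catalysed hydrolysis of the terminal isopropylidene ketal cleaves at the ketal carbon, so the C2'–O bond and both stereocenters are untouched (the oxygen of water leaves in acetone), while the primary acetate is stable in aqueous acetic acid at this temperature.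

**Compound list**

1 | 1,2:5,6-di-O-isopropylidene-D-mannitol | CC1(C)OC[C@@H](O1)[C@@H](O)[C@H](O)[C@H]1COC(C)(C)O1 | starting material
2 | (R)-2,2-dimethyl-1,3-dioxolane-4-carbaldehyde | O=C[C@H]1COC(C)(C)O1 | intermediate
3 | tryptophol, 2-(1H-indol-3-yl)ethan-1-ol | OCCc1c[nH]c2ccccc12 | starting material
4 | indole | c1ccc2[nH]ccc2c1 | starting material
5 | 1-[(4R)-2,2-dimethyl-1,3-dioxolan-4-yl]-1,3,4,9-tetrahydropyrano[3,4-b]indole (both C1 epimers) | C1(OCCc2c1[nH]c3ccccc23)[C@H]4COC(C)(C)O4 | intermediate
6 | 2-{2-[(S)-[(4S)-2,2-dimethyl-1,3-dioxolan-4-yl](1H-indol-3-yl)methyl]-1H-indol-3-yl}ethan-1-ol | OCCc1c([C@H](c2c[nH]c3ccccc23)[C@H]2COC(C)(C)O2)[nH]c2ccccc12 | intermediate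
7 | 2-{2-[(S)-[(4S)-2,2-dimethyl-1,3-dioxolan-4-yl](1H-indol-3-yl)methyl]-1H-indol-3-yl}ethyl acetate | CC(=O)OCCc1c([C@H](c2c[nH]c3ccccc23)[C@H]2COC(C)(C)O2)[nH]c2ccccc12 | intermediate
8 | Colletotryptin C, 2-{2-[(1S,2S)-2,3-dihydroxy-1-(1H-indol-3-yl)propyl]-1H-indol-3-yl}ethyl acetate | CC(=O)OCCc1c([C@H](c2c[nH]c3ccccc23)[C@H](O)CO)[nH]c2ccccc12 | target

**Step count and risks**

Total steps: 4. Longest linear sequence: 4 steps (1 → 2 → 6 → 7 → 8); 3 and 4 enter at step 2.

Steps most likely to fail:

Step 2. Ionisation of the pyran C1'–O bond next to the dioxolane may be slower than loss of the ketal, and facial discrimination at the cation may be modest; an unwanted C1' epimer would have to be removed by chromatography at 6. A more ionising medium is the first adjustment. The fallback runs from 3 back to 6 by known reactions only. Tryptophol 3 would be silylated (TBSCl, imidazole, DMF) to 3-[2-(tert-butyldimethylsilyloxy)ethyl]-1H-indole F1. C2-lithiation through the transient N-lithium carbamate (n-BuLi, then CO2, then t-BuLi, THF, −78 °C), addition to aldehyde 2 and aqueous work-up would give the N–H free 2-indolylcarbinol F2 as a mixture of carbinol epimers. This carbinol, whose chain oxygen can no longer re-close, would alkylate indole 4 under Brønsted acid catalysis ((PhO)2PO2H, 4 Å MS, CH2Cl2, rt) with water as the leaving group, giving the silyl-protected bis(indolyl)methine F3. Bu4NF in THF would then return the route to 6.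

Step 4. Under the acid needed to hydrolyse the ketal, the primary acetate may be partly solvolysed or the freed diol partly esterified by the medium, giving a mixture of acetates. The fallback runs from 6 to 8 and moves the hydrolysis in front of the esterification. Alcohol 6 would be hydrolysed (AcOH/H2O, 60 °C) to the triol F4. PhB(OH)2 (1 equiv, MgSO4, CH2Cl2) would mask only the 1,2-diol as the cyclic phenylboronate F5. Ac2O/pyridine would then esterify the one remaining hydroxyl to the boronate acetate F6, and exchange with pinacol (CH2Cl2, rt) would release 8 at neutral pH.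

Step 1. The α-alkoxy aldehyde may hydrate and oligomerise during aqueous isolation or storage, carrying water into the Lewis-acid step and slowly eroding the α-centre. The fallback runs from 1 back to 2. After cleavage as in step 1, the crude aldehyde would be reduced in the same flask (NaBH4, EtOH, 0 °C) to (S)-2,2-dimethyl-1,3-dioxolane-4-methanol F7, a distillable and storable alcohol. Oxidation under anhydrous conditions just before use (Dess–Martin periodinane, CH2Cl2, 0 °C to rt) would then deliver 2 free of hydrate.

**Further compounds**

F1 | step 2 | 3-[2-(tert-butyldimethylsilyloxy)ethyl]-1H-indole | CC(C)(C)[Si](C)(C)OCCc1c[nH]c2ccccc12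
F2 | step 2 | {3-[2-(tert-butyldimethylsilyloxy)ethyl]-1H-indol-2-yl}[(4R)-2,2-dimethyl-1,3-dioxolan-4-yl]methanol (both carbinol epimers) | CC(C)(C)[Si](C)(C)OCCc1c(C(O)[C@H]2COC(C)(C)O2)[nH]c2ccccc12
F3 | step 2 | 3-[2-(tert-butyldimethylsilyloxy)ethyl]-2-[(S)-[(4S)-2,2-dimethyl-1,3-dioxolan-4-yl](1H-indol-3-yl)methyl]-1H-indole | CC(C)(C)[Si](C)(C)OCCc1c([C@H](c2c[nH]c3ccccc23)[C@H]2COC(C)(C)O2)[nH]c2ccccc12
F4 | step 4 | 2-{2-[(1S,2S)-2,3-dihydroxy-1-(1H-indol-3-yl)propyl]-1H-indol-3-yl}ethan-1-ol | OCCc1c([C@H](c2c[nH]c3ccccc23)[C@H](O)CO)[nH]c2ccccc12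
F5 | step 4 | 2-{2-[(S)-(1H-indol-3-yl)[(4S)-2-phenyl-1,3,2-dioxaborolan-4-yl]methyl]-1H-indol-3-yl}ethan-1-ol | OCCc1c([C@H](c2c[nH]c3ccccc23)[C@H]2COB(c3ccccc3)O2)[nH]c2ccccc12
F6 | step 4 | 2-{2-[(S)-(1H-indol-3-yl)[(4S)-2-phenyl-1,3,2-dioxaborolan-4-yl]methyl]-1H-indol-3-yl}ethyl acetate | CC(=O)OCCc1c([C@H](c2c[nH]c3ccccc23)[C@H]2COB(c3ccccc3)O2)[nH]c2ccccc12
F7 | step 1 | (S)-2,2-dimethyl-1,3-dioxolane-4-methanol | OC[C@H]1COC(C)(C)O1
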